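**Retrosynthetic overview**

- Feature: on the cyclopentane ring (C5–C9) of the cis-fused cyclopenta[c]pyran, O-7 and C10 are cis on the convex face (the face of H-5/H-9), while the tertiary C8 hydroxyl points into the concave face under the pyran ring. A convex 7,8-epoxide whose C10 alkoxide has migrated onto C8 leaves exactly this pattern.
- Late disconnections: C1 isovalerate (lactol acylation), C7 coumarate (esterification) and three silyl ethers, leading back to a 7,8,10-triol carrying a PMB acetal at C1.
- Key disconnection: the C8–O and C10–O bonds of the triol, from the convex 7,8-epoxy-10-ol (epoxide migration, then hydroxide opening at C10), itself from the C7=C8 allylic alcohol.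
- Ring order: the dihydropyran ring comes first, from D-xylal (Ferrier glycosidation, oxidation to the 6-alkoxypyranone that carries C1). The cyclopentene comes second, by phosphine-catalysed [3+2] annulation with ethyl buta-2,3-dienoate (C8–C9 and C5–C6 bonds). C11 is added at C4 through the enol triflate.

Key step: step 10

Remark: iridoid numbering is used (C1 acetal carbon, O2, C3=C4, C5/C9 ring fusion, C6–C8, C10 on C8, C11 on C4). β is the face of H-5/H-9 (convex) and α the concave face. The two Ferrier anomers of step 1 are assumed to be separable by chromatography, as diastereomers normally are.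

**Route**

Step 1
Reactants: 1 3,4-di-O-acetyl-D-xylal; 2 4-methoxybenzyl alcohol
Product: 3 4-methoxybenzyl 4-O-acetyl-2,3-dideoxy-β-D-glycero-pent-2-enopyranoside (1,4-trans anomer)
Conditions: InCl3 (10 mol %), CH2Cl2, rt; chromatographic separation of the anomers
Reagents that add atoms: none
Why: Ferrier rearrangement, in which the Lewis acid ionises the allylic C3 acetate and the alcohol adds to C1 of the allyloxocarbenium ion; the 1,4-trans (β-D) anomer with both oxygens quasi-axial is expected to prevail, and because C1 is the only stereocentre that survives step 3, separating the anomers here turns anomeric purity into enantiomeric purity.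

Step 2
Reactants: 3 4-methoxybenzyl 4-O-acetyl-2,3-dideoxy-β-D-glycero-pent-2-enopyranoside
Product: 4 4-methoxybenzyl 2,3-dideoxy-β-D-glycero-pent-2-enopyranoside
Conditions: NaOMe (cat.), MeOH, 0 °C to rt
Reagents that add atoms: none
Why: Zemplén transesterification removes the acetate without touching the acetal or the alkene.

Step 3
Reactants: 4 4-methoxybenzyl 2,3-dideoxy-β-D-glycero-pent-2-enopyranoside
Product: 5 (R)-6-[(4-methoxybenzyl)oxy]-2H-pyran-3(6H)-one
Conditions: MnO2, CH2Cl2, rt
Reagents that add atoms: none
Why: Allylic alcohol oxidation with MnO2 under neutral conditions gives the enone without ionising the acetal, so the C1 configuration (the future iridoid C1) is kept.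

Step 4
Reactants: 5 (R)-6-[(4-methoxybenzyl)oxy]-2H-pyran-3(6H)-one; 6 ethyl buta-2,3-dienoate
Product: 7 ethyl (1R,4aS,7aS)-1-[(4-methoxybenzyl)oxy]-4-oxo-1,3,4,4a,5,7a-hexahydrocyclopenta[c]pyran-7-carboxylate (1β-OPMB, H-5β, H-9β, C4 ketone, C7=C8, C10 ethyl ester)
Conditions: PPh3 (10 mol %), toluene, 80 °C
Reagents that add atoms: none
Why: Phosphine-catalysed allenoate–enone [3+2] annulation, in which the phosphonium dienolate bonds through its ester-bearing α-carbon to the enone β-carbon (C9) on the face anti to the pseudo-axial anomeric PMB-oxy group and the enolate then closes onto the γ-carbon, so that the cis ring fusion (C5, C9) is set relative to C1 and the conjugated C7=C8 ester results.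

Step 5
Reactants: 7 ethyl (1R,4aS,7aS)-1-[(4-methoxybenzyl)oxy]-4-oxo-1,3,4,4a,5,7a-hexahydrocyclopenta[c]pyran-7-carboxylate
Product: 9 C3=C4 enol triflate of 7 (4-triflyloxy enol ether; C1/C5/C9 unchanged), via potassium C3-enolate 8 (not isolated)
Conditions: KHMDS, THF, −78 °C; then PhNTf2, −78 to 0 °C
Reagents that add atoms: N-phenyl-bis(trifluoromethanesulfonimide), O=S(=O)(N(c1ccccc1)S(=O)(=O)C(F)(F)F)C(F)(F)F
Why: Enol triflate formation, in which the hindered base removes a proton from the C3 methylene (more accessible than the ring-fusion methine C5–H and acidified by the ring oxygen, while the enoate γ-protons are far less acidic) and O-sulfonylation fixes the C3=C4 enol ether.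

Step 6
Reactants: 9 C3=C4 enol triflate
Product: 10 ethyl 4-(hydroxymethyl)-1β-(4-methoxybenzyloxy)-1,4a,5,7a-tetrahydrocyclopenta[c]pyran-7-carboxylate (C11 alcohol on the C3=C4 enol ether)
Conditions: Bu3SnCH2OH, Pd(PPh3)4 (5 mol %), LiCl, 1,4-dioxane, 90 °C; chromatography on Et3N-deactivated silica
Reagents that add atoms: (tributylstannyl)methanol, CCCC[Sn](CO)(CCCC)CCCC
Why: Stille coupling of a vinyl triflate with a hydroxymethylstannane, which transfers the hydroxymethyl group in preference to butyl and installs C11 with its free hydroxyl in one step under neutral conditions.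

Step 7
Reactants: 10 C11 alcohol
Product: 11 11-O-triisopropylsilyl ether of 10
Conditions: TIPSCl, imidazole, DMF, 0 °C to rt
Reagents that add atoms: triisopropylsilyl chloride, CC(C)[Si](Cl)(C(C)C)C(C)C
Why: Standard silylation of the only hydroxyl, with a group chosen to survive hydride reduction, peroxide and hot aqueous base.

Step 8
Reactants: 11 11-O-TIPS ethyl ester
Product: 12 C7=C8 allylic alcohol (10-hydroxy, 11-O-TIPS, 1β-OPMB)
Conditions: DIBAL-H (2.5 equiv), CH2Cl2, −78 °C; Rochelle salt work-up
Reagents that add atoms: none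
Why: 1,2-Reduction of the conjugated ester by DIBAL-H gives the allylic alcohol and leaves the acetal, enol ether and silyl ether intact at low temperature.

Step 9
Reactants: 12 C7=C8 allylic alcohol
Product: 13 7β,8β-epoxy-10-ol (convex epoxide; 11-O-TIPS, 1β-OPMB)
Conditions: VO(acac)2 (5 mol %), t-BuOOH (decane), CH2Cl2, 0 °C to rt
Reagents that add atoms: tert-butyl hydroperoxide, CC(C)(C)OO
Why: Vanadium-directed epoxidation oxidises only the alkene of the free allylic alcohol (the enol ether has no free hydroxyl next to it), and since the exocyclic CH2OH cannot choose a face the oxidant enters from the convex β face, the α face being covered by the pyran ring, which sets C7 and C8.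

Step 10
Reactants: 13 7β,8β-epoxy-10-ol
Product: 15 7β,8α,10-triol PMB acetal (O-7 β; tertiary 8-OH α; C10 β), via spiro 8α,10-epoxide 14 (not isolated)
Conditions: 0.5 M aq. NaOH/t-BuOH (1:1), 70 °C
Reagents that add atoms: water, O (delivered as hydroxide from NaOH, which is regenerated)
Why: The C10 alkoxide of 13 attacks C8 from the α face, anti to the epoxide C8–O bond, inverting C8 and releasing the C7 alkoxide with its β configuration untouched; hydroxide then opens the spiro epoxide 14 at its primary carbon C10 in an irreversible SN2 step that pulls the unfavourable epoxide equilibrium forward. The closest known reaction type is the Payne rearrangement–opening of 2,3-epoxy alcohols by hydroxide or thiolate at C1, which includes 2-alkyl cases where the migration terminus is fully substituted. The only ring closed is the transient oxirane of 14, in a 3-exo-tet mode, and no new ring remains in 15. The one new stereocentre, C8, is fixed by stereospecific backside displacement on the convex epoxide of step 9, so the tertiary hydroxyl lands on the concave face with C10 cis to O-7. The step needs opening at C10 after migration to outrun direct hydroxide attack at C7 of 13, and this is secured because C7 is a secondary ring carbon next to the quaternary C8 that must be reached from the concave face, whereas C10 of 14 is primary and exposed on the convex face. The PMB acetal, enol ether and TIPS ether are inert to aqueous base.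

Step 11
Reactants: 15 7β,8α,10-triol
Product: 16 10-O-tert-butyldimethylsilyl 7β,8α-diol
Conditions: TBSCl (1.1 equiv), imidazole, CH2Cl2, 0 °C
Reagents that add atoms: tert-butyldimethylsilyl chloride, CC(C)(C)[Si](C)(C)Cl
Why: Selective silylation of the primary C10 hydroxyl over the secondary C7 and tertiary C8 hydroxyls on steric grounds.

Step 12
Reactants: 17 (E)-4-hydroxycinnamic acid
Product: 19 (E)-4-(tert-butyldimethylsilyloxy)cinnamic acid, via bis-silylated acid 18 (not isolated)
Conditions: TBSCl (2.2 equiv), imidazole, DMF, rt; then AcOH, THF/H2O, rt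
Reagents that add atoms: tert-butyldimethylsilyl chloride, CC(C)(C)[Si](C)(C)Cl
Why: Exhaustive silylation followed by mild hydrolysis of the labile silyl ester, which leaves the aryl silyl ether and the E alkene unchanged.

Step 13
Reactants: 16 10-O-TBS 7β,8α-diol; 19 (E)-4-(tert-butyldimethylsilyloxy)cinnamic acid
Product: 20 7-O-[(E)-4-(tert-butyldimethylsilyloxy)cinnamoyl] ester (8α-OH free, 10-O-TBS, 11-O-TIPS, 1β-OPMB)
Conditions: DCC, DMAP, CH2Cl2, 0 °C to rt
Reagents that add atoms: none
Why: Steglich esterification acylates the secondary C7 hydroxyl on the convex face, while the tertiary concave C8 hydroxyl does not react under these conditions.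

Step 14
Reactants: 20 7-O-coumaroyl PMB acetal
Product: 21 C1 lactol (1β-OH drawn; anomers interconvert), other groups as in 20
Conditions: DDQ, CH2Cl2/pH 7 phosphate buffer, 0 °C; used directly in step 15
Reagents that add atoms: none
Why: Oxidative PMB cleavage, in which DDQ abstracts a benzylic hydride, water adds to the resulting aryl-stabilised oxocarbenium ion and the hemiacetal collapses to anisaldehyde and the lactol, whose oxygen is the original acetal oxygen; buffering protects the enol ether.

Step 15
Reactants: 21 C1 lactol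
Product: 22 1β-O-isovaleryl ester (trisilyl luzonoid A)
Conditions: isovaleric anhydride, Et3N, DMAP (cat.), CH2Cl2, −20 °C
Reagents that add atoms: 3-methylbutanoic anhydride, CC(C)CC(=O)OC(=O)CC(C)C
Why: Acylation of the hemiacetal hydroxyl, which should sit mainly pseudo-axial on the β face (anomeric effect, anti to the C9–C8 bond) and is acylated with retention under non-ionising conditions, while the tertiary C8 hydroxyl stays free.

Step 16
Reactants: 22 1β-O-isovaleryl trisilyl ether
Product: 23 luzonoid A
Conditions: TBAF/AcOH (1:1), THF, 0 °C to rt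
Reagents that add atoms: none
Why: Fluoride desilylation removes the C11 TIPS, C10 TBS and aryl TBS groups, and the acetic acid buffer suppresses base-induced migration of the coumarate from O-7 to the cis O-10 and cleavage of the acylal.

**Compound list**

1 | 3,4-di-O-acetyl-D-xylal | C1=C[C@@H](OC(C)=O)[C@H](OC(C)=O)CO1 | starting material
2 | 4-methoxybenzyl alcohol | COc1ccc(CO)cc1 | starting material
3 | 4-methoxybenzyl 4-O-acetyl-2,3-dideoxy-β-D-glycero-pent-2-enopyranoside | COc1ccc(CO[C@@H]2OC[C@@H](OC(C)=O)C=C2)cc1 | intermediate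
4 | 4-methoxybenzyl 2,3-dideoxy-β-D-glycero-pent-2-enopyranoside | COc1ccc(CO[C@@H]2OC[C@@H](O)C=C2)cc1 | intermediate
5 | (R)-6-[(4-methoxybenzyl)oxy]-2H-pyran-3(6H)-one | COc1ccc(CO[C@@H]2OCC(=O)C=C2)cc1 | intermediate
6 | ethyl buta-2,3-dienoate | CCOC(=O)C=C=C | starting material
7 | ethyl (1R,4aS,7aS)-1-[(4-methoxybenzyl)oxy]-4-oxo-1,3,4,4a,5,7a-hexahydrocyclopenta[c]pyran-7-carboxylate | COc1ccc(CO[C@@H]2OCC(=O)[C@H]3CC=C(C(=O)OCC)[C@@H]23)cc1 | intermediate
8 | potassium C3=C4 enolate of 7 (not isolated) | COc1ccc(CO[C@@H]2OC=C([O-])[C@H]3CC=C(C(=O)OCC)[C@@H]23)cc1.[K+] | intermediate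
9 | C3=C4 enol triflate of 7 | COc1ccc(CO[C@@H]2OC=C(OS(=O)(=O)C(F)(F)F)[C@H]3CC=C(C(=O)OCC)[C@@H]23)cc1 | intermediate
10 | 4-(hydroxymethyl) enol ether ethyl ester (C11 alcohol) | COc1ccc(CO[C@@H]2OC=C(CO)[C@H]3CC=C(C(=O)OCC)[C@@H]23)cc1 | intermediate
11 | 11-O-TIPS ether of 10 | COc1ccc(CO[C@@H]2OC=C(CO[Si](C(C)C)(C(C)C)C(C)C)[C@H]3CC=C(C(=O)OCC)[C@@H]23)cc1 | intermediate
12 | C7=C8 allylic alcohol (10-hydroxy, 11-O-TIPS) | COc1ccc(CO[C@@H]2OC=C(CO[Si](C(C)C)(C(C)C)C(C)C)[C@H]3CC=C(CO)[C@@H]23)cc1 | intermediate
13 | 7β,8β-epoxy-10-ol (key-step precursor) | COc1ccc(CO[C@@H]2OC=C(CO[Si](C(C)C)(C(C)C)C(C)C)[C@H]3C[C@@H]4O[C@]4(CO)[C@@H]23)cc1 | intermediate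
14 | spiro 8α,10-epoxide 7β-ol, present as its alkoxide (not isolated) | COc1ccc(CO[C@@H]2OC=C(CO[Si](C(C)C)(C(C)C)C(C)C)[C@H]3C[C@H](O)[C@]4(CO4)[C@@H]23)cc1 | intermediate
15 | 7β,8α,10-triol (key-step product) | COc1ccc(CO[C@@H]2OC=C(CO[Si](C(C)C)(C(C)C)C(C)C)[C@H]3C[C@H](O)[C@](O)(CO)[C@@H]23)cc1 | intermediate
16 | 10-O-TBS 7β,8α-diol | COc1ccc(CO[C@@H]2OC=C(CO[Si](C(C)C)(C(C)C)C(C)C)[C@H]3C[C@H](O)[C@](O)(CO[Si](C)(C)C(C)(C)C)[C@@H]23)cc1 | intermediate
17 | (E)-4-hydroxycinnamic acid | OC(=O)/C=C/c1ccc(O)cc1 | starting material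
18 | tert-butyldimethylsilyl (E)-4-(tert-butyldimethylsilyloxy)cinnamate (not isolated) | CC(C)(C)[Si](C)(C)OC(=O)/C=C/c1ccc(O[Si](C)(C)C(C)(C)C)cc1 | intermediate
19 | (E)-4-(tert-butyldimethylsilyloxy)cinnamic acid | OC(=O)/C=C/c1ccc(O[Si](C)(C)C(C)(C)C)cc1 | intermediate
20 | 7-O-[(E)-4-(TBSO)cinnamoyl] PMB acetal | COc1ccc(CO[C@@H]2OC=C(CO[Si](C(C)C)(C(C)C)C(C)C)[C@H]3C[C@H](OC(=O)/C=C/c4ccc(O[Si](C)(C)C(C)(C)C)cc4)[C@](O)(CO[Si](C)(C)C(C)(C)C)[C@@H]23)cc1 | intermediate
21 | C1 lactol (1β-OH) | O[C@@H]1OC=C(CO[Si](C(C)C)(C(C)C)C(C)C)[C@H]2C[C@H](OC(=O)/C=C/c3ccc(O[Si](C)(C)C(C)(C)C)cc3)[C@](O)(CO[Si](C)(C)C(C)(C)C)[C@@H]12 | intermediate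
22 | 1β-O-isovaleryl trisilyl ether | CC(C)CC(=O)O[C@@H]1OC=C(CO[Si](C(C)C)(C(C)C)C(C)C)[C@H]2C[C@H](OC(=O)/C=C/c3ccc(O[Si](C)(C)C(C)(C)C)cc3)[C@](O)(CO[Si](C)(C)C(C)(C)C)[C@@H]12 | intermediate
23 | luzonoid A | CC(C)CC(=O)O[C@@H]1OC=C(CO)[C@H]2C[C@H](OC(=O)/C=C/c3ccc(O)cc3)[C@](O)(CO)[C@@H]12 | target

**Step count**

Total steps: 16. Longest linear sequence: 15 (steps 1–11 and 13–16 from 1); step 12 is a one-step side branch.

**Steps most likely to fail**

1. Step 10 (key step). Backside entry of the C10 alkoxide at the fully substituted C8 from the concave face may be slow. Direct hydroxide attack at C7 could then compete, or the long heating in base could start to hydrolyse the C11 silyl ether. The fallback sets out from 13 and replaces epoxide migration by carbonate delivery. Cs2CO3 under CO2 (1 atm) in DMF turns the C10 alkoxide into its carbonate half-ester anion, which opens the epoxide at C8 in a 5-exo mode with the same inversion. This gives the 7β-hydroxy 8α,10-cyclic carbonate F1 without any intermolecular opening or hot hydroxide. K2CO3 in MeOH then removes the carbonate, and the route is rejoined at 15.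

2. Step 5. Enolisation may be poorly regioselective (C5 methine instead of C3 methylene), or the ring-fusion centre may epimerise through reversible enolate formation. The fallback sets out from 7 and moves the regiocontrol from kinetic deprotonation to an isolated thermodynamic enol ether. TMSOTf/Et3N in CH2Cl2 at 0 °C should give the alkoxy-substituted C3=C4 trimethylsilyl enol ether F2, which can be purified from any C4=C5 isomer. CsF and PhNTf2 in DME then convert F2 directly into the enol triflate, which is compatible with the ethyl ester, and the route is rejoined at 9.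

3. Step 15. The minor equatorial 1α-alkoxide may acylate faster than the favoured axial 1β-lactol, and the ring-opened hydroxy-aldehyde form may erode C9 under amine base. The fallback sets out from 21 and makes C1 the electrophile. Cl3CCN with K2CO3 in CH2Cl2 traps the more reactive equatorial alkoxide as the 1α-O-trichloroacetimidate F3. Isovaleric acid alone (CH2Cl2, rt, no promoter) then displaces the imidate with inversion to give the axial 1β-ester, so the kinetic preference that caused the failure now gives the right anomer. The route is rejoined at 22.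

**Further compounds**

F1 | step 10 | 7β-hydroxy 8α,10-cyclic carbonate (11-O-TIPS, 1β-OPMB) | COc1ccc(CO[C@@H]2OC=C(CO[Si](C(C)C)(C(C)C)C(C)C)[C@H]3C[C@H](O)[C@]4(COC(=O)O4)[C@@H]23)cc1
F2 | step 5 | C3=C4 trimethylsilyl enol ether of 7 | COc1ccc(CO[C@@H]2OC=C(O[Si](C)(C)C)[C@H]3CC=C(C(=O)OCC)[C@@H]23)cc1
F3 | step 15 | 1α-O-trichloroacetimidate of lactol 21 | ClC(Cl)(Cl)C(=N)O[C@H]1OC=C(CO[Si](C(C)C)(C(C)C)C(C)C)[C@H]2C[C@H](OC(=O)/C=C/c3ccc(O[Si](C)(C)C(C)(C)C)cc3)[C@](O)(CO[Si](C)(C)C(C)(C)C)[C@@H]12
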